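The data are simulated on assumed constants; scatter was added.

3 numbers were asked, one for each flask, and I reckoned all of them with one quantity.

in all of them: starting complex 0.10 M

| run | incoming ligand | remark | time |
|---|---|---|---|
| midnight | 0.071 M (fed, over 10 min) | run made earlier |  |
| summer | 0.18 M (fed, over 10 min) | run made earlier |  |
| eta | 0.0800 M (fed, over 10 min) |  | 12 h |
| delta | 0.150 M (fed, over 10 min) |  | 12 h |
| alpha | 0.250 M (fed, over 10 min) |  | 12 h |

| run | time / h | complex with one exchanged / % | complex with two exchanged / % |
|---|---|---|---|
| midnight | 0.667 | 9.8 | 1.2 |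
| midnight | 1.33 | 17.4 | 1.9 |
| midnight | 2.50 | 25.6 | 3.0 |
| midnight | 4.00 | 30.4 | 6.1 |
| midnight | 8.00 | 34.8 | 10.9 |
| summer | 0.667 | 20.4 | 2.0 |
| summer | 1.33 | 34.0 | 8.0 |
| summer | 2.50 | 38.9 | 15.8 |
| summer | 4.00 | 38.7 | 25.4 |
| summer | 8.00 | 34.2 | 36.5 |

(readings scatter by 0.5 percentage points)

- how much complex with one exchanged is there at the end, in percent of the starting complex charged: for each flask in turn (eta, delta, alpha)

- steps thought possible: starting complex + incoming ligand <-> leaving ligand + complex with one exchanged; leaving ligand -> by-product carried off; complex with two exchanged + incoming ligand -> over-reaction product; complex with one exchanged + incoming ligand <-> leaving ligand + complex with two exchanged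

I began from the first midnight reading. The complexes that had reacted gave a rate constant k of 7.81 × 10⁻⁴ M⁻¹ s⁻¹, with half the feed time taken off the clock. The summer run's highest reading of complex with one exchanged, 38.9%, lay close to 36.8%, the peak height of two consecutive steps with a selectivity factor of one. So I gave both exchanges the constant k. Then φ, the exposure, is k times the integral of c(incoming ligand) over time, and complex with one exchanged is φ·exp(−φ), peaking at φ equal to one.

Next I turned the settings one by one. By hand, the feed counted little, since its 10 min is shorter than 1/(k·c(incoming ligand)) even in alpha, and it does change nothing that matters. The hold came next. Early on, each unit of φ spends one incoming ligand per complex, so dφ/dt = k(c(incoming ligand, charged) − c(starting complex)·φ). This integrates to φ = charge ratio × (one − exp(−k·c(starting complex)·t)). At 12 h that bracket had reached 96.6%, so in my reckoning the hold counted little by then. The charge remained. It gave φ of 0.773 for eta, 1.45 for delta and 2.41 for alpha. My values were therefore 35.7%, 34.0% and 21.6%.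

The forecast gave 37.5%, 34% and 23%, with alpha “pushed well past its peak”, so it stood above my values in eta and alpha and level with mine in delta.

The flasks gave 38.0% in eta, 34.9% in delta and 17.7% in alpha.

    starting complex + incoming ligand ⇌ leaving ligand + complex with one exchanged (K = 1.20, k = 8.00 × 10⁻⁴ M⁻¹ s⁻¹)
    leaving ligand → by-product carried off (k = 2.80 × 10⁻⁴ s⁻¹)
    complex with two exchanged + incoming ligand → over-reaction product (k = 2.50 × 10⁻⁴ M⁻¹ s⁻¹)
    complex with one exchanged + incoming ligand ⇌ leaving ligand + complex with two exchanged (K = 3.00, k = 6.20 × 10⁻⁴ M⁻¹ s⁻¹)

In alpha, complex with two exchanged stood at 44.9% at the end. Exposure also gives the starting complex left, as exp(−φ). For delta that is 23.5%, and 20.5% stood there at 12.0 h. For alpha it is 8.98%, and the flask held 5.32%.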